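**Plan**
1. Retrosynthesis: the three pivalates come off last. The pyran (ring C) is cut at O1–C2, which is the C8a phenol attacking an (R)-benzylic carbinol with inversion. Ring A is then cut at C5–C6, C6–C7, C8–C8a and C4a–C8a into an α-diazo enone (C8a, C6, C5, C4a, the C4–C3–C2 chain, ring B) and a 1-methoxyalkyne (C7, C8, side chain).
2. Enabling feature: ring A is a 2,6-dialkyl-3-methoxyphenol. The hydroxyl sits on C8a, the side chain on C8 between the two oxygens, the methoxyl on C7, the propyl chain on C4a, and C5/C6 are unsubstituted. A vinylketene and a 1-methoxyalkyne combine in exactly this pattern.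
3. Forward: ring B is bought as resorcinol, acylated with succinic anhydride and carried to the diazo enone (steps 1–8). The alkyne comes from 2-methyl-2-vinyloxirane and chloroacetaldehyde dimethyl acetal (steps 9–11).
4. Ring A arises in step 12 (benzannulation) and ring C in step 14 (Mitsunobu closure). The esters are removed in step 15.
5. Stereochemistry: C2 comes from the CBS reduction of the aryl ketone (R) and is inverted to S on ring closure. The E olefin comes from the SN2′ opening of the vinyl epoxide and is not touched afterwards.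

Key step: step 12

Remark: locants follow flavan (2-arylchroman) numbering with ring B primed; TBS = tert-butyldimethylsilyl, pivalate = 2,2-dimethylpropanoate; ylide 9 and all un-numbered reagents are taken as purchased.

**Route**

Step 1
Reactants: 1 resorcinol; 2 succinic anhydride
Product: 3 4-(2,4-dihydroxyphenyl)-4-oxobutanoic acid
Conditions: AlCl3 (3 equiv), PhNO2, 25 → 60 °C; aq. HCl
Reagents that add atoms: none
Why: Friedel–Crafts acylation by the AlCl3-activated anhydride goes to C4 of resorcinol (para to one hydroxyl, ortho to the other), and the chelated ketone with its carboxylate chain deactivates the ring against a second acylation.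

Step 2
Reactants: 3 4-(2,4-dihydroxyphenyl)-4-oxobutanoic acid
Product: 4 4-(2,4-dihydroxyphenyl)-N-methoxy-N-methyl-4-oxobutanamide
Conditions: MeNHOMe·HCl, EDC·HCl, HOBt, N-methylmorpholine, DMF, 0 → 25 °C
Reagents that add atoms: N,O-dimethylhydroxylamine hydrochloride, CNOC.Cl
Why: Carbodiimide amide coupling, in which the amine outcompetes the two weakly nucleophilic ketone-conjugated phenols for the active ester; the Weinreb amide is chosen because it can later be taken to the aldehyde without a hydride that would attack aryl esters.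

Step 3
Reactants: 4 4-(2,4-dihydroxyphenyl)-N-methoxy-N-methyl-4-oxobutanamide
Product: 5 4-[4-(methoxy(methyl)amino)-4-oxobutanoyl]-1,3-phenylene bis(pivalate)
Conditions: PivCl (2.4 equiv), Et3N, DMAP (cat.), CH2Cl2, 0 → 25 °C
Reagents that add atoms: pivaloyl chloride, CC(C)(C)C(Cl)=O
Why: DMAP-catalysed O-acylation of both phenols (the chelated C2′ hydroxyl included) gives esters that are electron-withdrawing enough to suppress later benzylic ionisation and hindered enough to survive the amide base, the zirconium hydride and the fluoride steps.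

Step 4
Reactants: 5 4-[4-(methoxy(methyl)amino)-4-oxobutanoyl]-1,3-phenylene bis(pivalate)
Product: 6 (R)-4-[1-hydroxy-4-(methoxy(methyl)amino)-4-oxobutyl]-1,3-phenylene bis(pivalate)
Conditions: (S)-2-methyl-CBS-oxazaborolidine (0.15 equiv), BH3·SMe2, THF, −20 °C; MeOH
Reagents that add atoms: none
Why: Corey–Bakshi–Shibata reduction, in which the (S)-oxazaborolidine binds the ketone with the aryl group as the large substituent and delivers hydride to the face that gives the (R)-carbinol, while the amide and aryl esters are inert to borane at this temperature and the neutral medium offers the ortho pivalate no alkoxide to migrate to.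

Step 5
Reactants: 6 (R)-4-[1-hydroxy-4-(methoxy(methyl)amino)-4-oxobutyl]-1,3-phenylene bis(pivalate)
Product: 7 (R)-4-[1-(tert-butyldimethylsilyloxy)-4-(methoxy(methyl)amino)-4-oxobutyl]-1,3-phenylene bis(pivalate)
Conditions: TBSOTf, 2,6-lutidine, CH2Cl2, −78 → 0 °C (crude 6 used directly)
Reagents that add atoms: tert-butyldimethylsilyl triflate, CC(C)(C)[Si](C)(C)OS(=O)(=O)C(F)(F)F
Why: Silylation of a secondary alcohol with the silyl triflate and a hindered base is fast at low temperature, so the carbinol should be capped before lactonisation onto the amide or acyl transfer from the neighbouring pivalate can compete.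

Step 6
Reactants: 7 (R)-4-[1-(tert-butyldimethylsilyloxy)-4-(methoxy(methyl)amino)-4-oxobutyl]-1,3-phenylene bis(pivalate)
Product: 8 (R)-4-[1-(tert-butyldimethylsilyloxy)-4-oxobutyl]-1,3-phenylene bis(pivalate)
Conditions: Cp2Zr(H)Cl (Schwartz reagent, 1.5 equiv), THF, 25 °C; aq. work-up
Reagents that add atoms: none
Why: Hydrozirconation of the Weinreb amide gives a stable zirconated hemiaminal that releases the aldehyde on work-up, a reduction known to leave esters and silyl ethers untouched, which iBu2AlH could not guarantee for the aryl pivalates.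

Step 7
Reactants: 8 (R)-4-[1-(tert-butyldimethylsilyloxy)-4-oxobutyl]-1,3-phenylene bis(pivalate); 9 1-(triphenylphosphoranylidene)propan-2-one
Product: 10 (R,E)-7-[2,4-bis(pivaloyloxy)phenyl]-7-(tert-butyldimethylsilyloxy)hept-3-en-2-one
Conditions: CH2Cl2, 40 °C
Reagents that add atoms: none
Why: Wittig olefination with a ketone-stabilised ylide is E-selective with unhindered aliphatic aldehydes and needs no added base, so the esters and the silyl ether are safe.

Step 8
Reactants: 10 (R,E)-7-[2,4-bis(pivaloyloxy)phenyl]-7-(tert-butyldimethylsilyloxy)hept-3-en-2-one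
Product: 12 (R,E)-7-[2,4-bis(pivaloyloxy)phenyl]-7-(tert-butyldimethylsilyloxy)-1-diazohept-3-en-2-one, via trifluoroacetyl diketone 11 (not isolated)
Conditions: LiN(SiMe3)2, THF, −78 °C; CF3CO2CH2CF3; dilute HCl wash; then MsN3, Et3N, H2O (1 equiv), MeCN, 25 °C
Reagents that add atoms: methanesulfonyl azide, CS(=O)(=O)N=[N+]=[N-]; 2,2,2-trifluoroethyl trifluoroacetate, O=C(OCC(F)(F)F)C(F)(F)F (its trifluoroacetyl group appears only in 11)
Why: Detrifluoroacetylative (Regitz-type) diazo transfer, in which the kinetic lithium enolate forms at the methyl group, its trifluoroacetyl derivative 11 is acidic enough for Et3N-mediated transfer from MsN3, and loss of the trifluoroacetyl group leaves the α′-diazo enone, the established way to such compounds.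

Step 9
Reactants: 13 2-methyl-2-vinyloxirane
Product: 14 (E)-4-chloro-2-methylbut-2-en-1-ol
Conditions: TiCl4, CH2Cl2, −85 °C; aq. HCl
Reagents that add atoms: titanium tetrachloride, Cl[Ti](Cl)(Cl)Cl
Why: Lewis-acid opening of the vinyl epoxide with conjugate (SN2′) delivery of chloride to the vinyl terminus, a transformation precedented for this epoxide, should give mainly the E olefin because the titanium-bound CH2O group and the new CH2Cl group end up trans.

Step 10
Reactants: 14 (E)-4-chloro-2-methylbut-2-en-1-ol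
Product: 15 (E)-4-chloro-2-methylbut-2-enyl pivalate
Conditions: PivCl, pyridine, CH2Cl2, 0 °C
Reagents that add atoms: pivaloyl chloride, CC(C)(C)C(Cl)=O
Why: Routine acylation of a primary allylic alcohol; the pivalate matches the ring B esters so that one reagent removes all three at the end, and it resists the acetylide of the next step.

Step 11
Reactants: 16 chloroacetaldehyde dimethyl acetal; 15 (E)-4-chloro-2-methylbut-2-enyl pivalate
Product: 18 (E)-6-methoxy-2-methylhex-2-en-5-ynyl pivalate, via lithium methoxyacetylide 17 (not isolated)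
Conditions: 16 (1.3 equiv), LiNEt2 (3.0 equiv per 16), THF, 0 °C; then 15, NaI (0.1 equiv), DMPU, −78 → 25 °C; Et3N-deactivated silica
Reagents that add atoms: lithium diethylamide, CCN([Li])CC (its lithium appears only in 17)
Why: Threefold base-induced elimination of the chloroacetal gives 17, whose SN2 alkylation by a primary allylic halide (iodide catalysis) is the standard entry to 1-methoxyalkynes, and using exactly three equivalents of amide leaves no base to isomerise the skipped enyne or attack the pivalate.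

Step 12
Reactants: 12 (R,E)-7-[2,4-bis(pivaloyloxy)phenyl]-7-(tert-butyldimethylsilyloxy)-1-diazohept-3-en-2-one; 18 (E)-6-methoxy-2-methylhex-2-en-5-ynyl pivalate
Product: 23 (R,E)-4-{1-(tert-butyldimethylsilyloxy)-3-[2-hydroxy-4-methoxy-3-(3-methyl-4-(pivaloyloxy)but-2-enyl)phenyl]propyl}-1,3-phenylene bis(pivalate), via vinylketene 19 (not isolated), via vinylcyclobutenone 20 (not isolated), via dienylketene 21 (not isolated), via cyclohexadienone 22 (not isolated)
Conditions: 18 (1.5 equiv), ClCH2CH2Cl (degassed, 0.05 M), hν (medium-pressure Hg lamp, Pyrex filter), 25 °C; then 80 °C in the dark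
Reagents that add atoms: none
Why: Light above 300 nm expels N2 from 12 and the alkenyl group shifts to the carbene carbon (Wolff rearrangement, C5–C6) to give vinylketene 19, whose carbonyl carbon bonds to the nucleophilic alkyne carbon remote from the methoxyl while its α-carbon bonds to the methoxyl-bearing carbon ([2+2] cycloaddition closing the transient four-membered ring, C8–C8a and C6–C7) to give 20. Warming opens 20 by four-electron conrotatory ring opening to dienylketene 21, which closes ring A by thermal six-electron disrotatory electrocyclisation (C4a–C8a) to dienone 22 and tautomerises to phenol 23. The closest known reaction type is the photochemical diazo-ketone variant of the vinylketene–heteroalkyne (Danheiser) benzannulation, established for alkoxy- and siloxyalkynes. No stereocentre is created that survives, since the sp3 carbons of 20 and 22 are lost on aromatisation and the silylated C2 carbinol is remote and untouched. The step needs regioselectivity, which the polarisation of the ynol ether secures (side chain to C8 between the oxygens, methoxyl to C7, no isomer possible at C4a), and chemoselectivity for the electron-rich alkyne over the trisubstituted olefin, the esters and the doubly ortho-substituted product phenol, which the excess of 18 and Pyrex-filtered light (not absorbed by the aryl pivalates) support. The E geometry of the enone keeps the chain away from the ketene, so that no 1,5-hydrogen shift should intervene.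

Step 13
Reactants: 23 (R,E)-4-{1-(tert-butyldimethylsilyloxy)-3-[2-hydroxy-4-methoxy-3-(3-methyl-4-(pivaloyloxy)but-2-enyl)phenyl]propyl}-1,3-phenylene bis(pivalate)
Product: 24 (R,E)-4-{1-hydroxy-3-[2-hydroxy-4-methoxy-3-(3-methyl-4-(pivaloyloxy)but-2-enyl)phenyl]propyl}-1,3-phenylene bis(pivalate)
Conditions: HF·pyridine, pyridine, THF, 0 → 25 °C
Reagents that add atoms: none
Why: Fluoride cleavage of a secondary alkyl silyl ether under buffered acidic conditions never generates a free alkoxide next to the C2′ pivalate (no acyl shift) and leaves the esters, the aryl methyl ether and the olefin alone.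

Step 14
Reactants: 24 (R,E)-4-{1-hydroxy-3-[2-hydroxy-4-methoxy-3-(3-methyl-4-(pivaloyloxy)but-2-enyl)phenyl]propyl}-1,3-phenylene bis(pivalate)
Product: 25 (S,E)-4-{7-methoxy-8-[3-methyl-4-(pivaloyloxy)but-2-enyl]chroman-2-yl}-1,3-phenylene bis(pivalate)
Conditions: PPh3, DIAD, THF, 0 → 25 °C
Reagents that add atoms: none
Why: Intramolecular Mitsunobu etherification, in which the C8a phenoxide displaces the oxyphosphonium group of the (R)-carbinol in a 6-exo-tet SN2 reaction with inversion to the 2S centre, the two electron-withdrawing pivalates on ring B disfavouring ionisation to a benzylic cation.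

Step 15
Reactants: 25 (S,E)-4-{7-methoxy-8-[3-methyl-4-(pivaloyloxy)but-2-enyl]chroman-2-yl}-1,3-phenylene bis(pivalate)
Product: 26 morusyunnansin E, (S,E)-4-[8-(4-hydroxy-3-methylbut-2-enyl)-7-methoxychroman-2-yl]benzene-1,3-diol
Conditions: iBu2AlH (8 equiv), CH2Cl2, −78 → −40 °C; aq. potassium sodium tartrate
Reagents that add atoms: none
Why: Reductive ester cleavage with iBu2AlH at low temperature removes the two aryl pivalates and the allylic pivalate in one operation under non-ionising, non-basic conditions, so that C2 (prone to ring opening by an ortho or para phenoxide on heating, or by acid) and the allylic alcohol are not endangered.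

**Compound list**
1 | resorcinol | Oc1cccc(O)c1 | starting material
2 | succinic anhydride | O=C1CCC(=O)O1 | starting material
3 | 4-(2,4-dihydroxyphenyl)-4-oxobutanoic acid | O=C(O)CCC(=O)c1ccc(O)cc1O | intermediate
4 | 4-(2,4-dihydroxyphenyl)-N-methoxy-N-methyl-4-oxobutanamide | CON(C)C(=O)CCC(=O)c1ccc(O)cc1O | intermediate
5 | 4-[4-(methoxy(methyl)amino)-4-oxobutanoyl]-1,3-phenylene bis(pivalate) | CON(C)C(=O)CCC(=O)c1ccc(OC(=O)C(C)(C)C)cc1OC(=O)C(C)(C)C | intermediate
6 | (R)-4-[1-hydroxy-4-(methoxy(methyl)amino)-4-oxobutyl]-1,3-phenylene bis(pivalate) | CON(C)C(=O)CC[C@@H](O)c1ccc(OC(=O)C(C)(C)C)cc1OC(=O)C(C)(C)C | intermediate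
7 | (R)-4-[1-(tert-butyldimethylsilyloxy)-4-(methoxy(methyl)amino)-4-oxobutyl]-1,3-phenylene bis(pivalate) | CON(C)C(=O)CC[C@@H](O[Si](C)(C)C(C)(C)C)c1ccc(OC(=O)C(C)(C)C)cc1OC(=O)C(C)(C)C | intermediate
8 | (R)-4-[1-(tert-butyldimethylsilyloxy)-4-oxobutyl]-1,3-phenylene bis(pivalate) | O=CCC[C@@H](O[Si](C)(C)C(C)(C)C)c1ccc(OC(=O)C(C)(C)C)cc1OC(=O)C(C)(C)C | intermediate
9 | 1-(triphenylphosphoranylidene)propan-2-one | CC(=O)C=P(c1ccccc1)(c1ccccc1)c1ccccc1 | starting material
10 | (R,E)-7-[2,4-bis(pivaloyloxy)phenyl]-7-(tert-butyldimethylsilyloxy)hept-3-en-2-one | CC(=O)/C=C/CC[C@@H](O[Si](C)(C)C(C)(C)C)c1ccc(OC(=O)C(C)(C)C)cc1OC(=O)C(C)(C)C | intermediate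
11 | (R,E)-9-[2,4-bis(pivaloyloxy)phenyl]-9-(tert-butyldimethylsilyloxy)-1,1,1-trifluoronon-5-ene-2,4-dione (trifluoroacetyl diketone, not isolated) | O=C(CC(=O)C(F)(F)F)/C=C/CC[C@@H](O[Si](C)(C)C(C)(C)C)c1ccc(OC(=O)C(C)(C)C)cc1OC(=O)C(C)(C)C | intermediate
12 | (R,E)-7-[2,4-bis(pivaloyloxy)phenyl]-7-(tert-butyldimethylsilyloxy)-1-diazohept-3-en-2-one | [N-]=[N+]=CC(=O)/C=C/CC[C@@H](O[Si](C)(C)C(C)(C)C)c1ccc(OC(=O)C(C)(C)C)cc1OC(=O)C(C)(C)C | intermediate
13 | 2-methyl-2-vinyloxirane | CC1(C=C)CO1 | starting material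
14 | (E)-4-chloro-2-methylbut-2-en-1-ol | ClC/C=C(\C)CO | intermediate
15 | (E)-4-chloro-2-methylbut-2-enyl pivalate | ClC/C=C(\C)COC(=O)C(C)(C)C | intermediate
16 | chloroacetaldehyde dimethyl acetal | COC(CCl)OC | starting material
17 | lithium methoxyacetylide (not isolated) | COC#C[Li] | intermediate
18 | (E)-6-methoxy-2-methylhex-2-en-5-ynyl pivalate | COC#CC/C=C(\C)COC(=O)C(C)(C)C | intermediate
19 | (R,E)-7-[2,4-bis(pivaloyloxy)phenyl]-7-(tert-butyldimethylsilyloxy)hepta-1,3-dien-1-one (vinylketene, not isolated) | O=C=C/C=C/CC[C@@H](O[Si](C)(C)C(C)(C)C)c1ccc(OC(=O)C(C)(C)C)cc1OC(=O)C(C)(C)C | intermediate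
20 | 4-{(R,E)-5-[2,4-bis(pivaloyloxy)phenyl]-5-(tert-butyldimethylsilyloxy)pent-1-enyl}-3-methoxy-2-[(E)-3-methyl-4-(pivaloyloxy)but-2-enyl]cyclobut-2-en-1-one (ring C4 unassigned, not isolated) | COC1=C(C/C=C(\C)COC(=O)C(C)(C)C)C(=O)C1/C=C/CC[C@@H](O[Si](C)(C)C(C)(C)C)c1ccc(OC(=O)C(C)(C)C)cc1OC(=O)C(C)(C)C | intermediate
21 | (3E,5E,9R)-9-[2,4-bis(pivaloyloxy)phenyl]-9-(tert-butyldimethylsilyloxy)-3-methoxy-2-[(E)-3-methyl-4-(pivaloyloxy)but-2-enyl]nona-1,3,5-trien-1-one (dienylketene, not isolated) | O=C=C(C/C=C(\C)COC(=O)C(C)(C)C)/C(OC)=C\C=C\CC[C@@H](O[Si](C)(C)C(C)(C)C)c1ccc(OC(=O)C(C)(C)C)cc1OC(=O)C(C)(C)C | intermediate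
22 | 6-{(R)-3-[2,4-bis(pivaloyloxy)phenyl]-3-(tert-butyldimethylsilyloxy)propyl}-3-methoxy-2-[(E)-3-methyl-4-(pivaloyloxy)but-2-enyl]cyclohexa-2,4-dien-1-one (ring C6 unassigned, not isolated) | COC1=C(C/C=C(\C)COC(=O)C(C)(C)C)C(=O)C(CC[C@@H](O[Si](C)(C)C(C)(C)C)c2ccc(OC(=O)C(C)(C)C)cc2OC(=O)C(C)(C)C)C=C1 | intermediate
23 | (R,E)-4-{1-(tert-butyldimethylsilyloxy)-3-[2-hydroxy-4-methoxy-3-(3-methyl-4-(pivaloyloxy)but-2-enyl)phenyl]propyl}-1,3-phenylene bis(pivalate) | COc1ccc(CC[C@@H](O[Si](C)(C)C(C)(C)C)c2ccc(OC(=O)C(C)(C)C)cc2OC(=O)C(C)(C)C)c(O)c1C/C=C(\C)COC(=O)C(C)(C)C | intermediate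
24 | (R,E)-4-{1-hydroxy-3-[2-hydroxy-4-methoxy-3-(3-methyl-4-(pivaloyloxy)but-2-enyl)phenyl]propyl}-1,3-phenylene bis(pivalate) | COc1ccc(CC[C@@H](O)c2ccc(OC(=O)C(C)(C)C)cc2OC(=O)C(C)(C)C)c(O)c1C/C=C(\C)COC(=O)C(C)(C)C | intermediate
25 | (S,E)-4-{7-methoxy-8-[3-methyl-4-(pivaloyloxy)but-2-enyl]chroman-2-yl}-1,3-phenylene bis(pivalate) | COc1ccc2c(c1C/C=C(\C)COC(=O)C(C)(C)C)O[C@H](c1ccc(OC(=O)C(C)(C)C)cc1OC(=O)C(C)(C)C)CC2 | intermediate
26 | morusyunnansin E, (S,E)-4-[8-(4-hydroxy-3-methylbut-2-enyl)-7-methoxychroman-2-yl]benzene-1,3-diol | COc1ccc2c(c1C/C=C(\C)CO)O[C@H](c1ccc(O)cc1O)CC2 | target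

**Step count**
Total: 15 steps. Longest linear sequence: 12 steps (steps 1–8, then 12–15); steps 9–11 form the convergent alkyne branch.

**Steps most likely to fail, with fallbacks**

1. Step 12. Capture of the vinylketene by the methyl ynol ether may be slower than ketene dimerisation or acylation of the product phenol. E/Z photoisomerisation of the enone followed by a 1,5-hydrogen shift could also intervene, and the methyl ynol ether may hydrate or polymerise on handling. The fallback keeps the benzannulation but changes the alkyne class to a shielded siloxyalkyne, the standard ketenophile for this annulation, and installs the C7 methyl ether afterwards. It sets out from 15 and 12 and comes back at 25. Compound 15 would be coupled with HC≡CMgBr (CuCl cat., THF) to (E)-2-methylhex-2-en-5-ynyl pivalate F1. Its lithium acetylide (LiN(SiMe3)2, THF, −78 °C) would be oxidised to the ynolate with LiOOtBu and silylated with iPr3SiOTf to (E)-2-methyl-6-(triisopropylsilyloxy)hex-2-en-5-ynyl pivalate F2. Irradiation of 12 with F2 and heating as in step 12 should give (R,E)-4-{1-(tert-butyldimethylsilyloxy)-3-[2-hydroxy-3-(3-methyl-4-(pivaloyloxy)but-2-enyl)-4-(triisopropylsilyloxy)phenyl]propyl}-1,3-phenylene bis(pivalate) F3. HF·pyridine would free the carbinol while the aryl silyl ether persists, giving (R,E)-4-{1-hydroxy-3-[2-hydroxy-3-(3-methyl-4-(pivaloyloxy)but-2-enyl)-4-(triisopropylsilyloxy)phenyl]propyl}-1,3-phenylene bis(pivalate) F4. Mitsunobu closure as in step 14 would give (S,E)-4-{8-[3-methyl-4-(pivaloyloxy)but-2-enyl]-7-(triisopropylsilyloxy)chroman-2-yl}-1,3-phenylene bis(pivalate) F5. Desilylative methylation (CsF, MeI, DMF) would then convert the C7 silyl ether into the methyl ether, rejoining the route at 25.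

2. Step 11. The acetylide or residual amide may attack the pivalate, substitution may go SN2′, or the base may isomerise the skipped enyne to a conjugated allenyl or enynyl ether. The fallback replaces the alkylation of a basic organolithium by a neutral palladium-catalysed cross-coupling. It sets out from 17 (made from 16 as in step 11) and 15 and comes back at 18. Compound 17 would be quenched with Bu3SnCl to tributyl(methoxyethynyl)stannane F6, which is purified and coupled with 15 under zerovalent palladium catalysis (Pd(PPh3)4, THF, 50 °C; Stille coupling through the π-allyl complex, bond formation at the unhindered terminus, the allylic chloride ionising far faster than the allylic pivalate) to give 18.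

3. Step 14. The betaine may shift the C2′ pivaloyl group onto the free carbinol before activation, the ortho ester may participate in the displacement, or the oxyphosphonium ion may eliminate to the styrene. Any of these would cost yield or configurational purity. The fallback separates activation from ring closure (Williamson-type closure), so that the carbinol is never free under basic conditions. It sets out from 23 and comes back at 25. The hindered phenol of 23 would be acetylated (Ac2O, DMAP, pyridine) to (R,E)-4-{3-[2-acetoxy-4-methoxy-3-(3-methyl-4-(pivaloyloxy)but-2-enyl)phenyl]-1-(tert-butyldimethylsilyloxy)propyl}-1,3-phenylene bis(pivalate) F7. HF·pyridine would give (R,E)-4-{3-[2-acetoxy-4-methoxy-3-(3-methyl-4-(pivaloyloxy)but-2-enyl)phenyl]-1-hydroxypropyl}-1,3-phenylene bis(pivalate) F8. MsCl/Et3N at −30 °C would give, with retention, (R,E)-4-{3-[2-acetoxy-4-methoxy-3-(3-methyl-4-(pivaloyloxy)but-2-enyl)phenyl]-1-(methylsulfonyloxy)propyl}-1,3-phenylene bis(pivalate) F9, used crude. K2CO3 in MeOH/THF at 0 °C should cleave the aryl acetate much faster than the pivalates, and the phenoxide then displaces the mesylate intramolecularly with inversion to give 25.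

**Further compounds**
F1 | step 12 | (E)-2-methylhex-2-en-5-ynyl pivalate | C#CC/C=C(\C)COC(=O)C(C)(C)C
F2 | step 12 | (E)-2-methyl-6-(triisopropylsilyloxy)hex-2-en-5-ynyl pivalate | CC(C)[Si](C(C)C)(C(C)C)OC#CC/C=C(\C)COC(=O)C(C)(C)C
F3 | step 12 | (R,E)-4-{1-(tert-butyldimethylsilyloxy)-3-[2-hydroxy-3-(3-methyl-4-(pivaloyloxy)but-2-enyl)-4-(triisopropylsilyloxy)phenyl]propyl}-1,3-phenylene bis(pivalate) | CC(C)[Si](C(C)C)(C(C)C)Oc1ccc(CC[C@@H](O[Si](C)(C)C(C)(C)C)c2ccc(OC(=O)C(C)(C)C)cc2OC(=O)C(C)(C)C)c(O)c1C/C=C(\C)COC(=O)C(C)(C)C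
F4 | step 12 | (R,E)-4-{1-hydroxy-3-[2-hydroxy-3-(3-methyl-4-(pivaloyloxy)but-2-enyl)-4-(triisopropylsilyloxy)phenyl]propyl}-1,3-phenylene bis(pivalate) | CC(C)[Si](C(C)C)(C(C)C)Oc1ccc(CC[C@@H](O)c2ccc(OC(=O)C(C)(C)C)cc2OC(=O)C(C)(C)C)c(O)c1C/C=C(\C)COC(=O)C(C)(C)C
F5 | step 12 | (S,E)-4-{8-[3-methyl-4-(pivaloyloxy)but-2-enyl]-7-(triisopropylsilyloxy)chroman-2-yl}-1,3-phenylene bis(pivalate) | CC(C)[Si](C(C)C)(C(C)C)Oc1ccc2c(c1C/C=C(\C)COC(=O)C(C)(C)C)O[C@H](c1ccc(OC(=O)C(C)(C)C)cc1OC(=O)C(C)(C)C)CC2
F6 | step 11 | tributyl(methoxyethynyl)stannane | CCCC[Sn](CCCC)(CCCC)C#COC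
F7 | step 14 | (R,E)-4-{3-[2-acetoxy-4-methoxy-3-(3-methyl-4-(pivaloyloxy)but-2-enyl)phenyl]-1-(tert-butyldimethylsilyloxy)propyl}-1,3-phenylene bis(pivalate) | COc1ccc(CC[C@@H](O[Si](C)(C)C(C)(C)C)c2ccc(OC(=O)C(C)(C)C)cc2OC(=O)C(C)(C)C)c(OC(C)=O)c1C/C=C(\C)COC(=O)C(C)(C)C
F8 | step 14 | (R,E)-4-{3-[2-acetoxy-4-methoxy-3-(3-methyl-4-(pivaloyloxy)but-2-enyl)phenyl]-1-hydroxypropyl}-1,3-phenylene bis(pivalate) | COc1ccc(CC[C@@H](O)c2ccc(OC(=O)C(C)(C)C)cc2OC(=O)C(C)(C)C)c(OC(C)=O)c1C/C=C(\C)COC(=O)C(C)(C)C
F9 | step 14 | (R,E)-4-{3-[2-acetoxy-4-methoxy-3-(3-methyl-4-(pivaloyloxy)but-2-enyl)phenyl]-1-(methylsulfonyloxy)propyl}-1,3-phenylene bis(pivalate) | COc1ccc(CC[C@@H](OS(C)(=O)=O)c2ccc(OC(=O)C(C)(C)C)cc2OC(=O)C(C)(C)C)c(OC(C)=O)c1C/C=C(\C)COC(=O)C(C)(C)C
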